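| flask | left-handed substrate | right-handed substrate | solid reagent | free catalyst | remark | time |
|---|---|---|---|---|---|---|
| dawn | 0.10 M | 0.10 M | 0.11 M | 46 µM | run made earlier |  |
| noon | 0.10 M | 0.10 M | 0.11 M | 190 µM | run made earlier |  |
| dusk | 0.15 M | 0.15 M | 0.11 M | 93 µM | run made earlier |  |
| alpha | 0.10 M | 0.10 M | 0.110 M | 93 µM |  | 10 d |
| zeta | 0.10 M | 0.10 M | 0.110 M | 93 µM |  | 40 d |

| run | time / d | right-handed substrate / % | left-handed substrate / % |
|---|---|---|---|
| dawn | 1.04 | 48.8 | 49.4 |
| dawn | 1.67 | 49.4 | 48.4 |
| dawn | 2.50 | 49.6 | 46.5 |
| dawn | 4.00 | 50.4 | 43.6 |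
| dawn | 8.00 | 50.6 | 37.8 |
| dawn | 12.0 | 50.4 | 36.0 |
| noon | 2.08 | 49.6 | 41.6 |
| noon | 4.00 | 49.9 | 33.1 |
| noon | 6.00 | 49.3 | 24.2 |
| noon | 8.00 | 49.4 | 20.0 |
| noon | 10.0 | 49.2 | 15.4 |
| noon | 12.0 | 50.2 | 12.7 |
| dusk | 1.04 | 50.8 | 48.3 |
| dusk | 1.67 | 50.4 | 46.8 |
| dusk | 3.00 | 50.6 | 43.5 |
| dusk | 6.00 | 49.8 | 35.0 |
| dusk | 12.0 | 49.6 | 28.5 |

(scatter of a reading: 0.5 percentage points)

- free catalyst is single-handed; left-handed substrate and right-handed substrate are mirror images of each other, charged as a racemate, each of them at the stated concentration
- given per volume of solution although it is solid: solid reagent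
- on the list of suspects stand: free catalyst + right-handed substrate <-> catalyst intermediate B; solid reagent <-> partner; partner + catalyst intermediate B -> free catalyst + right-handed product; partner + catalyst intermediate A -> free catalyst + left-handed product; free catalyst + left-handed substrate <-> catalyst intermediate A; partner + free catalyst -> spent catalyst A; free catalyst -> spent catalyst B
- at the start none of the solid reagent is in solution
- an excess is below zero if the other one leads

1. the winner by excess of right-handed substrate over left-handed substrate among what is left of the two; "neither" if no more than 2 percentage points parts them (alpha / zeta / neither)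
2. excess of right-handed substrate over left-handed substrate among what is left of the two at the end, alpha
3. excess of right-handed substrate over left-handed substrate among what is left of the two at the end, zeta

**Two flasks.** Dawn held half the free catalyst of zeta, and you can watch it stall: its left-handed substrate fell 5.8 percentage points and then 1.8 points over two equal spans, while right-handed substrate stayed flat. I read this as a kinetic resolution with a dying catalyst, so I reckon the end of zeta from that death, not from a fitted curve.

**The fork.** Follow one molecule of partner. Meeting catalyst intermediate A, it makes left-handed product and frees the catalyst; meeting free catalyst, it makes spent catalyst A. Partner stands in both rates, so it cancels from the odds. If catalyst intermediate A keeps in equilibrium with free catalyst, those odds go with [left-handed substrate], and each free catalyst lost to spent catalyst A goes with the removal of a fixed fraction of the left-handed substrate remaining.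

**My reckoning.** Continuing dawn's shrinking falls, I put its end near 35.2 %. That gives 7.64 mM⁻¹, the reach: ln of start over end [left-handed substrate], per catalyst charged. For zeta it leaves 49.2 % of the left-handed charge, an excess of 34.1 %. At one partner per left-handed substrate turned over, this needs 50.8 mM of solid reagent, less than the 0.110 M charged. The reach gives an end, not a time, so for alpha at 10 d I take a rough guide: dusk, with the same charge of free catalyst but more of both substrates, read an excess of 27.0 % at 12.0 d. That is less than my zeta, so I name zeta.

**The forecast.** It names zeta: 33 % (28 % to 37 %) for alpha and 38.5 % (33 % to 45 %) for zeta, on the ground that “the catalyst dies while plenty of reagent remains”. My zeta lies lower, inside its range.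

**The flask.** The winner is zeta, with 28.9 % for alpha and 36.8 % for zeta.

    free catalyst + right-handed substrate ⇌ catalyst intermediate B (K = 3.24 M⁻¹, k = 24.6 M⁻¹ s⁻¹)
    solid reagent ⇌ partner, rate k2*(cs2 - [partner]) while solid is left; crystals form when [partner] > cs2 (solubility = 35.0 mM, k = 6.26 × 10⁻⁶ s⁻¹)
    partner + catalyst intermediate B → free catalyst + right-handed product (k = 0.00178 M⁻¹ s⁻¹)
    partner + catalyst intermediate A → free catalyst + left-handed product (k = 0.150 M⁻¹ s⁻¹)
    free catalyst + left-handed substrate ⇌ catalyst intermediate A (K = 8.62 M⁻¹, k = 4.72 M⁻¹ s⁻¹)
    partner + free catalyst → spent catalyst A (k = 1.54 × 10⁻⁴ M⁻¹ s⁻¹)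
    free catalyst → spent catalyst B (k = 2.77 × 10⁻⁹ s⁻¹)

**The odds.** In zeta at 4.20 d, catalyst intermediate A falls back 170 times faster than it goes on, and at 40.0 d spent catalyst A holds 99.9 % of the catalyst, with 46 % of the left-handed substrate left against 49.2 % from the reach. The neighbouring flask with 5.6 × 10⁻⁵ M of free catalyst ends with 63 % of its left-handed substrate left, against 65.2 % from the same reach, at an excess of 22.8 %.

Readings and results are calculated with made-up constants, and the scatter is random.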